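**Plan**
- Feature: C1 (H, 3,4-dimethoxyphenyl, bonded to benzo carbon C8a) and C2 (H, CH3, bonded to C3) are neighbouring sp3 methines of the carbocycle fused to the dimethoxybenzo ring, with aryl and methyl trans. Read backwards, they are an aryl and a methyl group placed on opposite faces of a C1=C2 styrene bond whose C2 carries boron in place of C3.
- Cuts, in order: C3=C4 (ring-closing metathesis), C4=CH2 (Wittig on an unmasked aldehyde), C2–C3 (Zweifel olefination of a C2 boronate), then C1–aryl and C2–CH3 together (conjunctive cross-coupling), then C2–B and C8a–C1 (hydroboration, Sonogashira).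
- Forward: both benzene rings are bought. The C8a–C1–C2 chain is grown on 6-bromoveratraldehyde, the three-component coupling brings in the second arene and the methyl group, C3 is attached, and the only ring that is made, the six-membered carbocycle, closes last.
- Stereochemistry: C1 (R) and C2 (S) are both set in the coupling. The relative configuration comes from stereospecific anti addition to a Z-alkene and the absolute one from the chiral bisphosphine on palladium. C2 passes through the Zweifel step with retention, and no later step touches either centre.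
- Boron carries the rigid cis-diol made from acenaphthoquinone, B(mac), instead of pinacol, because β-substituted alkenyl pinacol boronates tend to undergo plain Suzuki-type transfer.

Key step: step 7

Assumption: the dihydronaphthalene numbering (C1–C4, C4a, C8a) is also used for the corresponding atoms of all open-chain intermediates.
Assumption: which enantiomer of the MandyPhos ligand sends palladium to the C1-Si face of this Z β-aryl alkene is settled in a trial run. Both enantiomers are sold, and the route is drawn for the one that gives (1R,2S).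

**Step 1**
Reactants: 1 2-bromo-4,5-dimethoxybenzaldehyde; 2 trimethylsilylacetylene
Product: 3 4,5-dimethoxy-2-[(trimethylsilyl)ethynyl]benzaldehyde
Conditions: PdCl2(PPh3)2 (2 mol %), CuI (4 mol %), Et3N, THF, 60 °C
Reagents that add atoms: none
Why: Sonogashira coupling, in which the ortho-formyl group activates the otherwise electron-rich C–Br bond toward oxidative addition and the silyl cap prevents reaction at the second alkyne terminus.

**Step 2**
Reactants: 3 4,5-dimethoxy-2-[(trimethylsilyl)ethynyl]benzaldehyde
Product: 4 2-{4,5-dimethoxy-2-[(trimethylsilyl)ethynyl]phenyl}-1,3-dioxolane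
Conditions: HOCH2CH2OH (5 equiv), p-TsOH·H2O (5 mol %), toluene, reflux, Dean–Stark
Reagents that add atoms: ethylene glycol, OCCO
Why: Acid-catalysed acetalisation driven by azeotropic removal of water masks the aldehyde against the organolithium reagents of steps 7 and 8, and the silylated alkyne is inert to the acid.

**Step 3**
Reactants: 4 2-{4,5-dimethoxy-2-[(trimethylsilyl)ethynyl]phenyl}-1,3-dioxolane
Product: 5 2-(2-ethynyl-4,5-dimethoxyphenyl)-1,3-dioxolane
Conditions: K2CO3 (0.2 equiv), MeOH, rt
Reagents that add atoms: none
Why: Base-catalysed methanolysis of the C(sp)–Si bond (protodesilylation) frees the terminal alkyne under conditions that leave the acetal untouched.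

**Step 4**
Reactants: 6 acenaphthoquinone (acenaphthylene-1,2-dione)
Product: 7 cis-1,2-dimethyl-1,2-dihydroacenaphthylene-1,2-diol (meso, 1R,2S; "mac diol")
Conditions: AlMe3 (3 equiv), toluene, 0 °C to rt; aq. Rochelle salt; recrystallisation
Reagents that add atoms: trimethylaluminium, C[Al](C)C
Why: Double 1,2-addition of methyl to the 1,2-diketone, in which the second methyl should enter anti to the bulky aluminium alkoxide and so give the cis-diol; any trans isomer is removed by crystallisation and could not bridge boron in step 5 anyway.

**Step 5**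
Reactants: 5 2-(2-ethynyl-4,5-dimethoxyphenyl)-1,3-dioxolane; 8 catecholborane; 7 cis-1,2-dimethyl-1,2-dihydroacenaphthylene-1,2-diol
Product: 10 (Z)-2-[2-(1,3-dioxolan-2-yl)-4,5-dimethoxyphenyl]ethenylboronic acid B(mac) ester (cyclic ester of diol 7), via Z-styryl catechol boronate 9 (not isolated)
Conditions: 5 (1.2 equiv), [Rh(cod)Cl]2 (1.5 mol %), P(i-Pr)3 (6 mol %), Et3N (1 equiv), cyclohexane, rt; then 7, THF, rt
Reagents that add atoms: none
Why: Rhodium-catalysed trans-hydroboration of a terminal alkyne, which runs through a rhodium vinylidene so that boron ends on C2 cis to the aryl group (Z), followed by transesterification of the labile catechol ester with the chelating cis-diol.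

**Step 6**
Reactants: 11 3,4-dimethoxyphenol
Product: 12 3,4-dimethoxyphenyl trifluoromethanesulfonate
Conditions: Tf2O (1.1 equiv), pyridine (2 equiv), CH2Cl2, 0 °C
Reagents that add atoms: triflic anhydride, O=S(=O)(OS(=O)(=O)C(F)(F)F)C(F)(F)F
Why: O-Sulfonylation of a phenol gives the halide-free aryl electrophile that the cationic palladium pathway of step 7 requires.

**Step 7**
Reactants: 10 (Z)-styryl-B(mac) ester; 13 methyllithium; 12 3,4-dimethoxyphenyl trifluoromethanesulfonate
Product: 15 (1R,2S)-1-(3,4-dimethoxyphenyl)-1-[2-(1,3-dioxolan-2-yl)-4,5-dimethoxyphenyl]propan-2-ylboronic acid B(mac) ester, via lithium methyl styryl borate 14 (not isolated)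
Conditions: MeLi (1.0 equiv, low-halide, Et2O), Et2O, 0 °C to rt, evaporate; Pd(OAc)2 (3 mol %), MandyPhos [PAr2, Ar = 4-MeO-3,5-Me2C6H2] (3.6 mol %), 12 (1.2 equiv), THF, 60 °C
Reagents that add atoms: none
Why: Methyllithium adds to the vacant boron orbital of 10 to give ate complex 14; the cationic arylpalladium(II) species formed from 12 by oxidative addition binds the C1=C2 bond and provokes a 1,2-metallate shift in which methyl moves from boron to C2 on the face opposite palladium while palladium becomes σ-bonded to benzylic C1, and reductive elimination with retention then makes the C1–aryl bond. The closest known reaction type is the enantioselective Pd/MandyPhos conjunctive cross-coupling of β-substituted alkenyl-B(mac) ate complexes with aryl triflates, which is stereospecific in the alkene geometry; a β-aryl Z-alkene and methyl as the migrating group lie at the edge of that scope. No ring closes in this step. The relative configuration of C1 and C2 follows from the net anti addition to the geometrically pure Z-alkene (the 1,2-trans ring once C3 replaces boron), and the absolute configuration from the ligand, which has to place palladium on the face that is Si at C1, so that aryl enters C1 from its Si face and methyl enters C2 from its Re face to give (1R,2S). The step needs the metallate shift to beat direct boron-to-palladium transfer of the styryl or methyl group and C–C reductive elimination to beat loss of the C2 hydrogen: the shielded oxygen atoms of the mac ester disfavour the Pd–O–B contact that transmetallation requires, the halide-free triflate medium keeps palladium cationic and alkene-seeking, and the wide-bite-angle bisphosphine speeds reductive elimination. Regiochemistry is inherent because the migrating group can only reach the boron-bearing carbon, and the C1 centre, whose two arenes differ only in one ortho substituent, is defined cleanly because one arene is already part of the alkene and the other is delivered by palladium.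

**Step 8**
Reactants: 15 (1R,2S)-1,1-diarylpropan-2-yl-B(mac) ester
Product: 18 2-{2-[(1R,2S)-1-(3,4-dimethoxyphenyl)-2,3-dimethylbut-3-en-1-yl]-4,5-dimethoxyphenyl}-1,3-dioxolane, via lithium isopropenyl borate 16 (not isolated), via beta-iodo boronate 17 (not isolated)
Conditions: 2-bromopropene, t-BuLi (2 equiv per bromide), Et2O, −78 °C; 15, THF, −78 °C; I2, THF, −78 °C; NaOMe, MeOH, −78 °C to rt
Reagents that add atoms: isopropenyllithium, [Li]C(C)=C, made in the flask from 2-bromopropene, C=C(C)Br
Why: Zweifel olefination, in which iodine activates the alkenyl group of ate complex 16, C2 (the only carbon ligand able to migrate) shifts from boron to C3 with retention of configuration, and methoxide triggers elimination of boron and iodide from 17, while C1 is not involved.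

**Step 9**
Reactants: 18 alkene acetal
Product: 19 2-[(1R,2S)-1-(3,4-dimethoxyphenyl)-2,3-dimethylbut-3-en-1-yl]-4,5-dimethoxybenzaldehyde
Conditions: 1 M HCl, THF, rt
Reagents that add atoms: water, O
Why: Acid-catalysed acetal hydrolysis, which is fast for an electron-rich aryl dioxolane and mild enough to leave the 1,1-disubstituted alkene and both stereocentres untouched.

**Step 10**
Reactants: 19 aldehyde
Product: 20 1-[(1R,2S)-1-(3,4-dimethoxyphenyl)-2,3-dimethylbut-3-en-1-yl]-2-ethenyl-4,5-dimethoxybenzene
Conditions: Ph3PCH3Br (1.5 equiv), KOt-Bu (1.4 equiv), THF, 0 °C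
Reagents that add atoms: methylenetriphenylphosphorane, C=P(c1ccccc1)(c1ccccc1)c1ccccc1, made in the flask from methyltriphenylphosphonium bromide, C[P+](c1ccccc1)(c1ccccc1)c1ccccc1.[Br-]
Why: Wittig methylenation of a non-enolisable aryl aldehyde; the phosphonium salt is kept in slight excess over the base, so no free alkoxide is left to attack the doubly benzylic C1–H.

**Step 11**
Reactants: 20 diene
Product: 21 (1R,2S)-1-(3,4-dimethoxyphenyl)-6,7-dimethoxy-2,3-dimethyl-1,2-dihydronaphthalene (target)
Conditions: Grubbs second-generation catalyst (5 mol %), CH2Cl2, 40 °C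
Reagents that add atoms: none
Why: Ring-closing metathesis, in which ruthenium loads on the styrene terminus and closes onto the isopropenyl group to form the six-membered ring with its trisubstituted C3=C4 bond and lose ethene, under neutral conditions that leave C1 and C2 as set.

**Compound list**
1 | 2-bromo-4,5-dimethoxybenzaldehyde | COc1cc(Br)c(C=O)cc1OC | starting material
2 | trimethylsilylacetylene | C#C[Si](C)(C)C | starting material
3 | 4,5-dimethoxy-2-[(trimethylsilyl)ethynyl]benzaldehyde | COc1cc(C#C[Si](C)(C)C)c(C=O)cc1OC | intermediate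
4 | 2-{4,5-dimethoxy-2-[(trimethylsilyl)ethynyl]phenyl}-1,3-dioxolane | COc1cc(C#C[Si](C)(C)C)c(C2OCCO2)cc1OC | intermediate
5 | 2-(2-ethynyl-4,5-dimethoxyphenyl)-1,3-dioxolane | COc1cc(C#C)c(C2OCCO2)cc1OC | intermediate
6 | acenaphthoquinone | O=C1C(=O)c2cccc3cccc1c23 | starting material
7 | cis-1,2-dimethyl-1,2-dihydroacenaphthylene-1,2-diol (meso) | C[C@@]1(O)c2cccc3cccc(c23)[C@]1(C)O | intermediate
8 | catecholborane | B1Oc2ccccc2O1 | starting material
9 | (Z)-styryl catechol boronate (not isolated) | COc1cc(/C=C\B2Oc3ccccc3O2)c(C4OCCO4)cc1OC | intermediate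
10 | (Z)-2-[2-(1,3-dioxolan-2-yl)-4,5-dimethoxyphenyl]ethenyl-B(mac) ester | COc1cc(/C=C\B2O[C@]3(C)c4cccc5cccc(c45)[C@]3(C)O2)c(C6OCCO6)cc1OC | intermediate
11 | 3,4-dimethoxyphenol | COc1ccc(O)cc1OC | starting material
12 | 3,4-dimethoxyphenyl trifluoromethanesulfonate | COc1ccc(OS(=O)(=O)C(F)(F)F)cc1OC | intermediate
13 | methyllithium | [Li]C | starting material
14 | lithium methyl[(Z)-styryl]borate of 10 (not isolated; configuration at boron undefined) | [Li+].COc1cc(/C=C\[B-]2(C)O[C@]3(C)c4cccc5cccc(c45)[C@]3(C)O2)c(C6OCCO6)cc1OC | intermediate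
15 | (1R,2S)-1-(3,4-dimethoxyphenyl)-1-[2-(1,3-dioxolan-2-yl)-4,5-dimethoxyphenyl]propan-2-yl-B(mac) ester | COc1ccc([C@H](c2cc(OC)c(OC)cc2C3OCCO3)[C@H](C)B4O[C@]5(C)c6cccc7cccc(c67)[C@]5(C)O4)cc1OC | intermediate
16 | lithium isopropenyl borate of 15 (not isolated; C1 and C2 as in 15) | [Li+].COc1ccc([C@H](c2cc(OC)c(OC)cc2C3OCCO3)[C@H](C)[B-]4(C(C)=C)O[C@]5(C)c6cccc7cccc(c67)[C@]5(C)O4)cc1OC | intermediate
17 | β-iodo boronate, C3 bearing CH3, CH2I and B(mac) (not isolated; C3 undefined, C1 and C2 as in 15) | COc1ccc([C@H](c2cc(OC)c(OC)cc2C3OCCO3)[C@H](C)C(C)(CI)B4O[C@]5(C)c6cccc7cccc(c67)[C@]5(C)O4)cc1OC | intermediate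
18 | 2-{2-[(1R,2S)-1-(3,4-dimethoxyphenyl)-2,3-dimethylbut-3-en-1-yl]-4,5-dimethoxyphenyl}-1,3-dioxolane | COc1ccc([C@H](c2cc(OC)c(OC)cc2C3OCCO3)[C@H](C)C(C)=C)cc1OC | intermediate
19 | 2-[(1R,2S)-1-(3,4-dimethoxyphenyl)-2,3-dimethylbut-3-en-1-yl]-4,5-dimethoxybenzaldehyde | COc1ccc([C@H](c2cc(OC)c(OC)cc2C=O)[C@H](C)C(C)=C)cc1OC | intermediate
20 | 1-[(1R,2S)-1-(3,4-dimethoxyphenyl)-2,3-dimethylbut-3-en-1-yl]-2-ethenyl-4,5-dimethoxybenzene | COc1ccc([C@H](c2cc(OC)c(OC)cc2C=C)[C@H](C)C(C)=C)cc1OC | intermediate
21 | (1R,2S)-1-(3,4-dimethoxyphenyl)-6,7-dimethoxy-2,3-dimethyl-1,2-dihydronaphthalene | COc1ccc([C@@H]2c3cc(OC)c(OC)cc3C=C(C)[C@H]2C)cc1OC | target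

Total step count: 11.
Longest linear sequence: 9 steps (1, 2, 3, 5, 7, 8, 9, 10, 11, starting from 1). Steps 4 and 6 are one-step side branches.

**Steps most likely to fail**

Step 7.
- What may go wrong: direct transfer of the styryl or methyl group from boron to palladium may outrun the metallate shift. The benzylpalladium intermediate may lose the C2 hydrogen by β-hydride elimination before the C–C bond forms. Face selection on a Z β-aryl alkene may also be weaker than on simpler alkenes.
- Fallback (sets out from 5, returns at 18): the methyl group is installed first, and aryl and boron are added instead. Alkyne 5 is C-methylated (n-BuLi, MeI, THF) to 2-[4,5-dimethoxy-2-(prop-1-yn-1-yl)phenyl]-1,3-dioxolane F1, and semihydrogenation over Lindlar catalyst gives the (Z)-propenylarene F2.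
- F2 is submitted to the cooperative copper/palladium-catalysed enantioselective syn-arylboration with 4-bromo-1,2-dimethoxybenzene and B2pin2 (chiral NHC–CuCl, Pd/RuPhos, NaOt-Bu). Borylcupration puts boron on C2 and copper on benzylic C1, and stereoretentive copper-to-palladium transfer and reductive elimination deliver the aryl group syn to boron.
- On the Z-alkene this corresponds to the same (1R,2S) arrangement, in the form of the pinacol boronate F3. F3 is carried through the olefination of step 8 and gives 18.

Step 5.
- What may go wrong: leakage through ordinary syn hydroboration, or rhodium-hydride-mediated Z-to-E isomerisation of the product, would erode the alkene geometry. Any E isomer is translated by step 7 into the 1,2-cis series.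
- Fallback (sets out from 5, returns at 10): the geometry is set by syn delivery of hydrogen to a triple bond. The lithium acetylide of 5 (n-BuLi, THF, −78 °C) is trapped with B(Oi-Pr)3 and the borate is neutralised with ethereal HCl to give the diisopropyl alkynylboronate F4.
- Diol 7 displaces isopropanol to give the alkynyl-B(mac) ester F5, and cis-semihydrogenation over Lindlar catalyst (H2, dioxane, pyridine) gives 10.

Step 8.
- What may go wrong: ate-complex formation at the crowded secondary boron centre next to the diarylmethyl group may be slow or reversible, and iodine may then be consumed by free alkenyllithium instead of by the ate complex.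
- Fallback (sets out from 15, returns at 18): C3 is inserted with a small carbenoid and no electrophilic halogen. Matteson homologation with LiCHCl2 (CH2Cl2, n-BuLi, THF, −100 °C; ZnCl2) moves C2 onto the new carbon with retention and gives the α-chloro boronate F6, and MeMgBr displaces chloride through a second 1,2-shift to the homologated secondary boronate F7.
- Oxidation (NaBO3, THF/H2O) gives the secondary alcohol F8, Dess–Martin oxidation gives the methyl ketone F9, and Wittig methylenation (Ph3P=CH2, THF, 0 °C) gives 18. The undefined carbinol centre disappears on the way.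

**Further compounds**
F1 | step 7 | 2-[4,5-dimethoxy-2-(prop-1-yn-1-yl)phenyl]-1,3-dioxolane | COc1cc(C#CC)c(C2OCCO2)cc1OC
F2 | step 7 | 2-{4,5-dimethoxy-2-[(Z)-prop-1-en-1-yl]phenyl}-1,3-dioxolane | COc1cc(/C=C\C)c(C2OCCO2)cc1OC
F3 | step 7 | (1R,2S)-1-(3,4-dimethoxyphenyl)-1-[2-(1,3-dioxolan-2-yl)-4,5-dimethoxyphenyl]propan-2-ylboronic acid pinacol ester | COc1ccc([C@H](c2cc(OC)c(OC)cc2C3OCCO3)[C@H](C)B4OC(C)(C)C(C)(C)O4)cc1OC
F4 | step 5 | diisopropyl [2-(1,3-dioxolan-2-yl)-4,5-dimethoxyphenyl]ethynylboronate | COc1cc(C#CB(OC(C)C)OC(C)C)c(C2OCCO2)cc1OC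
F5 | step 5 | [2-(1,3-dioxolan-2-yl)-4,5-dimethoxyphenyl]ethynyl-B(mac) ester | COc1cc(C#CB2O[C@]3(C)c4cccc5cccc(c45)[C@]3(C)O2)c(C6OCCO6)cc1OC
F6 | step 8 | α-chloro boronate, C3 bearing H, Cl and B(mac) (C1 and C2 as in 15, C3 undefined) | COc1ccc([C@H](c2cc(OC)c(OC)cc2C3OCCO3)[C@H](C)C(Cl)B4O[C@]5(C)c6cccc7cccc(c67)[C@]5(C)O4)cc1OC
F7 | step 8 | homologated secondary boronate, C3 bearing H, CH3 and B(mac) (C1 and C2 as in 15, C3 undefined) | COc1ccc([C@H](c2cc(OC)c(OC)cc2C3OCCO3)[C@H](C)C(C)B4O[C@]5(C)c6cccc7cccc(c67)[C@]5(C)O4)cc1OC
F8 | step 8 | 4-(3,4-dimethoxyphenyl)-4-[2-(1,3-dioxolan-2-yl)-4,5-dimethoxyphenyl]-3-methylbutan-2-ol (C1 and C2 as in 15, carbinol centre undefined) | COc1ccc([C@H](c2cc(OC)c(OC)cc2C3OCCO3)[C@H](C)C(C)O)cc1OC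
F9 | step 8 | (3S,4R)-4-(3,4-dimethoxyphenyl)-4-[2-(1,3-dioxolan-2-yl)-4,5-dimethoxyphenyl]-3-methylbutan-2-one | COc1ccc([C@H](c2cc(OC)c(OC)cc2C3OCCO3)[C@H](C)C(C)=O)cc1OC
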